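The acyl chain on O3 of ring C is a beta-hydroxy ester: C1 is the ester carbonyl, C2 a methylene, C3 the S carbinol, then C4, and C5 is benzylic to catechol ring D. The C1 carbonyl and the C3 hydroxyl therefore stand in the 1,3-relation that an epoxide plus carbon monoxide delivers.
Disconnections: the six phenolic benzyl ethers go first (final hydrogenolysis). C1 is then excised as CO, which cuts C1-O3 and C1-C2 together and leaves O3-free tetra-O-benzylcatechin and the S terminal epoxide spanning chain C2-C3.
Fragments: the alcohol comes from (+)-catechin by fourfold phenol benzylation. The epoxide comes from 3,4-dihydroxybenzaldehyde by benzylation, reduction, chlorination, allyl Grignard coupling (C4-C5), epoxidation and hydrolytic kinetic resolution.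
Rings: none of rings A, B, C or D is built. A, B and C arrive in catechin with 2R,3S in place, and D arrives in the aldehyde. The only ring made is the oxirane, and the key step opens it again.
Key step: step 8

Assumption: the flavan part is taken exactly as written in the SMILES, 2R,3S with the 2-aryl and 3-acyloxy groups trans, which is the configuration of (+)-catechin. Chain C3 is S.

Step 1
Reactants: 1 (+)-catechin
Product: 2 5,7,3',4'-tetra-O-benzyl-(+)-catechin
Conditions: BnBr (4.3 equiv), K2CO3 (4.5 equiv), DMF, 0 °C to rt, Ar
Reagents that add atoms: benzyl bromide, BrCc1ccccc1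
Why: Williamson ether synthesis in which K2CO3 ionises only the four phenols and not the aliphatic O3-H, so O3 should stay free, while the low temperature under argon holds back C-benzylation of ring A and base-induced epimerisation at C2, so that 2R,3S is kept.

Step 2
Reactants: 3 3,4-dihydroxybenzaldehyde
Product: 4 3,4-bis(benzyloxy)benzaldehyde
Conditions: BnBr (2.3 equiv), K2CO3 (2.5 equiv), DMF, 60 °C
Reagents that add atoms: benzyl bromide, BrCc1ccccc1
Why: Williamson ether synthesis on both catechol hydroxyls, a routine protection that the aldehyde tolerates (4 can also be bought).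

Step 3
Reactants: 4 3,4-bis(benzyloxy)benzaldehyde
Product: 5 [3,4-bis(benzyloxy)phenyl]methanol
Conditions: NaBH4, MeOH/THF, 0 °C
Reagents that add atoms: none
Why: Borohydride reduction of an aromatic aldehyde to the benzylic alcohol, which leaves aryl benzyl ethers untouched.

Step 4
Reactants: 5 [3,4-bis(benzyloxy)phenyl]methanol
Product: 6 3,4-bis(benzyloxy)benzyl chloride
Conditions: SOCl2 (1.2 equiv), CH2Cl2, 0 °C to rt; concentrated and used crude
Reagents that add atoms: thionyl chloride, O=S(Cl)Cl
Why: Deoxychlorination of an electron-rich benzylic alcohol with thionyl chloride is fast at low temperature and spares the benzyl ethers, and the labile chloride is carried on without purification.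

Step 5
Reactants: 6 3,4-bis(benzyloxy)benzyl chloride; 7 allylmagnesium bromide
Product: 8 4-[3,4-bis(benzyloxy)phenyl]but-1-ene
Conditions: 7 (1.5 equiv), Et2O/THF, 0 °C to rt, 6 added to the Grignard solution
Reagents that add atoms: none
Why: Uncatalysed SN2-type coupling of an allyl Grignard reagent with a benzylic chloride forms chain C4-C5, and adding the chloride to excess Grignard reagent limits benzylic homocoupling.

Step 6
Reactants: 8 4-[3,4-bis(benzyloxy)phenyl]but-1-ene
Product: 9 rac-2-{2-[3,4-bis(benzyloxy)phenyl]ethyl}oxirane
Conditions: mCPBA (1.3 equiv), CH2Cl2, 0 °C to rt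
Reagents that add atoms: 3-chloroperoxybenzoic acid, O=C(OO)c1cccc(Cl)c1
Why: Prilezhaev epoxidation of the only alkene, which gives the racemate because nothing biases the alkene faces, so the configuration is sorted out in step 7.

Step 7
Reactants: 9 rac-2-{2-[3,4-bis(benzyloxy)phenyl]ethyl}oxirane
Product: 10 (S)-2-{2-[3,4-bis(benzyloxy)phenyl]ethyl}oxirane
Conditions: (S,S)-(salen)Co(OAc) (1 mol%, from (S,S)-(salen)Co, AcOH, air; salen = N,N'-bis(3,5-di-tert-butylsalicylidene)cyclohexane-1,2-diaminate), H2O (0.55 equiv), THF, 0 °C to rt; chromatography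
Reagents that add atoms: none
Why: Hydrolytic kinetic resolution in which the S,S complex of trivalent cobalt hydrates the R enantiomer of a monoalkyl epoxide at its terminal carbon much faster than the S enantiomer, so with slightly more than half an equivalent of water the S epoxide should remain in high enantiomeric purity and is separated from the polar diol co-product, which fixes chain C3.

Step 8
Reactants: 10 (S)-2-{2-[3,4-bis(benzyloxy)phenyl]ethyl}oxirane; 2 5,7,3',4'-tetra-O-benzyl-(+)-catechin
Product: 13 hexa-O-benzylphylloflavan, via alkylcobalt tetracarbonyl 11 (not isolated), via acylcobalt tetracarbonyl 12 (not isolated)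
Conditions: Co2(CO)8 (10 mol%), 3-hydroxypyridine (20 mol%), CO (60 bar), 2 (4 equiv), dry THF (about 0.8 M in 2), 65 °C, autoclave; surplus 2 recovered
Reagents that add atoms: carbon monoxide, [C-]#[O+]
Why: Proposed new method: 3-hydroxypyridine disproportionates Co2(CO)8 to [Co(CO)4]- paired with a hydroxypyridinium proton donor, the anion opens the hydrogen-bond-activated epoxide 10 by SN2 attack at the terminal CH2 (chain C2) to give alkylcobalt 11, migratory insertion of CO gives acylcobalt 12 (C1-C2 formed), and O3-H of 2, with the pyridine as acyl relay, cleaves the acyl-cobalt bond (C1-O3 formed) and regenerates HCo(CO)4. The closest known reaction types are the methoxycarbonylation of enantiopure terminal epoxides with the same catalyst pair in methanol and the alternating epoxide/CO copolymerisation it causes without added alcohol, in which a secondary carbinol chain end at low concentration takes up the acyl group; a hindered secondary alcohol as a discrete, non-solvent partner has not been shown. No ring is closed and no stereocentre is created: the C3-O bond of the epoxide is never broken, so chain C3 keeps the S configuration of 10, and C2 and C3 of ring C are spectators because benzylation blocks the quinone methide path to C2 epimerisation. Regioselectivity for the terminal carbon is secured by the steric bias of the monosubstituted epoxide. Chemoselectivity of acyl transfer for O3 over the chain carbinol that each turnover unveils is not secured by structure, since that carbinol is the nucleophile of the copolymerisation, and is therefore enforced by a fourfold excess of 2 at high concentration. The high CO pressure favours insertion over beta-hydride elimination from 11, and strictly dry conditions keep water from competing for 12.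

Step 9
Reactants: 13 hexa-O-benzylphylloflavan
Product: 14 phylloflavan
Conditions: H2 (1 atm), 10% Pd/C, degassed THF/MeOH (1:1), rt; filtration under Ar
Reagents that add atoms: none
Why: Heterogeneous hydrogenolysis of aryl benzyl ethers is the standard last step for flavan-3-ol esters and, under neutral conditions at 1 atm, should leave the ester, the secondary carbinol, the three stereocentres and the more slowly cleaved cyclic C2-O1 bond of ring C intact.

Compound list
1 | (+)-catechin, (2R,3S)-2-(3,4-dihydroxyphenyl)chroman-3,5,7-triol | O[C@H]1Cc2c(O)cc(O)cc2O[C@@H]1c1ccc(O)c(O)c1 | starting material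
2 | 5,7,3',4'-tetra-O-benzyl-(+)-catechin, (2R,3S)-5,7-bis(benzyloxy)-2-[3,4-bis(benzyloxy)phenyl]chroman-3-ol | O[C@H]1Cc2c(OCc3ccccc3)cc(OCc3ccccc3)cc2O[C@@H]1c1ccc(OCc2ccccc2)c(OCc2ccccc2)c1 | intermediate
3 | 3,4-dihydroxybenzaldehyde | O=Cc1ccc(O)c(O)c1 | starting material
4 | 3,4-bis(benzyloxy)benzaldehyde | O=Cc1ccc(OCc2ccccc2)c(OCc2ccccc2)c1 | intermediate
5 | [3,4-bis(benzyloxy)phenyl]methanol | OCc1ccc(OCc2ccccc2)c(OCc2ccccc2)c1 | intermediate
6 | 3,4-bis(benzyloxy)benzyl chloride | ClCc1ccc(OCc2ccccc2)c(OCc2ccccc2)c1 | intermediate
7 | allylmagnesium bromide | C=CC[Mg]Br | starting material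
8 | 4-[3,4-bis(benzyloxy)phenyl]but-1-ene | C=CCCc1ccc(OCc2ccccc2)c(OCc2ccccc2)c1 | intermediate
9 | rac-2-{2-[3,4-bis(benzyloxy)phenyl]ethyl}oxirane | C1OC1CCc1ccc(OCc2ccccc2)c(OCc2ccccc2)c1 | intermediate
10 | (S)-2-{2-[3,4-bis(benzyloxy)phenyl]ethyl}oxirane | C1O[C@H]1CCc1ccc(OCc2ccccc2)c(OCc2ccccc2)c1 | intermediate
11 | {(2S)-4-[3,4-bis(benzyloxy)phenyl]-2-hydroxybutyl}tetracarbonylcobalt (not isolated) | O=C=[Co](=C=O)(=C=O)(=C=O)C[C@@H](O)CCc1ccc(OCc2ccccc2)c(OCc2ccccc2)c1 | intermediate
12 | {(3S)-5-[3,4-bis(benzyloxy)phenyl]-3-hydroxypentanoyl}tetracarbonylcobalt (not isolated) | O=C=[Co](=C=O)(=C=O)(=C=O)C(=O)C[C@@H](O)CCc1ccc(OCc2ccccc2)c(OCc2ccccc2)c1 | intermediate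
13 | hexa-O-benzylphylloflavan, (2R,3S)-5,7-bis(benzyloxy)-2-[3,4-bis(benzyloxy)phenyl]chroman-3-yl (3S)-5-[3,4-bis(benzyloxy)phenyl]-3-hydroxypentanoate | O=C(C[C@@H](O)CCc1ccc(OCc2ccccc2)c(OCc2ccccc2)c1)O[C@H]1Cc2c(OCc3ccccc3)cc(OCc3ccccc3)cc2O[C@@H]1c1ccc(OCc2ccccc2)c(OCc2ccccc2)c1 | intermediate
14 | phylloflavan, (2R,3S)-2-(3,4-dihydroxyphenyl)-5,7-dihydroxychroman-3-yl (3S)-5-(3,4-dihydroxyphenyl)-3-hydroxypentanoate | O=C(C[C@@H](O)CCc1ccc(O)c(O)c1)O[C@H]1Cc2c(O)cc(O)cc2O[C@@H]1c1ccc(O)c(O)c1 | target

Total step count: 9
Longest linear sequence: 8 steps (steps 2 to 9, from 3,4-dihydroxybenzaldehyde)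

Steps most likely to fail

Step 8. Acyl transfer to the hindered O3-H may be too slow. The acyl group would then be handed on to the chain carbinol of product already formed (oligoester growth), the acylcobalt could close on its own hydroxyl, or the alkylcobalt could decay by beta-hydride elimination.
The fallback uses known chemistry only, sets out from 10 and comes back at 13.
- The same catalyst pair in MeOH/THF under CO (the established methoxycarbonylation) should give methyl (3S)-5-[3,4-bis(benzyloxy)phenyl]-3-hydroxypentanoate F1.
- TBSCl and imidazole in DMF convert it into its tert-butyldimethylsilyl ether F2.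
- LiOH in THF/H2O followed by mild acidification gives (3S)-5-[3,4-bis(benzyloxy)phenyl]-3-[(tert-butyldimethylsilyl)oxy]pentanoic acid F3.
- Steglich esterification (EDC·HCl, DMAP, CH2Cl2) with 2 gives O-silylated hexa-O-benzylphylloflavan F4.
- HF·pyridine in THF removes the silyl group to reach 13.

Step 7. The resolution may stall or lose selectivity because the lipophilic epoxide and water do not share a phase, which would leave insufficient enantiomeric purity. Half of the material is also lost by design.
The fallback replaces resolution by the chiral pool, sets out from 6 and comes back at 10, bypassing steps 5 to 7.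
- Magnesium turnings in dilute THF at 0 °C convert 6 into 3,4-bis(benzyloxy)benzylmagnesium chloride F5.
- With Li2CuCl4 (3 mol%) at -40 °C, F5 opens commercial (S)-epichlorohydrin (ClC[C@@H]1CO1) at its epoxide CH2 and gives (2S)-1-chloro-4-[3,4-bis(benzyloxy)phenyl]butan-2-ol F6.
- NaOH in THF/H2O closes the new oxirane without touching the stereocentre and gives 10.

Step 9. Removal of six benzyl groups may stop short. Prolonged exposure may start hydrogenolytic opening of the benzylic C2-O1 bond of ring C, and the two catechols may oxidise in air during filtration.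
The fallback replaces reduction by Lewis acid cleavage, sets out from 13 and comes back at 14. BCl3 with pentamethylbenzene as benzyl cation scavenger in CH2Cl2 at -78 °C, quenched with MeOH, should release all six phenols with no metal surface and no filtration. It makes no new compound (F0).

Further compounds
F1 | step 8 | methyl (3S)-5-[3,4-bis(benzyloxy)phenyl]-3-hydroxypentanoate | COC(=O)C[C@@H](O)CCc1ccc(OCc2ccccc2)c(OCc2ccccc2)c1
F2 | step 8 | methyl (3S)-5-[3,4-bis(benzyloxy)phenyl]-3-[(tert-butyldimethylsilyl)oxy]pentanoate | COC(=O)C[C@@H](O[Si](C)(C)C(C)(C)C)CCc1ccc(OCc2ccccc2)c(OCc2ccccc2)c1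
F3 | step 8 | (3S)-5-[3,4-bis(benzyloxy)phenyl]-3-[(tert-butyldimethylsilyl)oxy]pentanoic acid | OC(=O)C[C@@H](O[Si](C)(C)C(C)(C)C)CCc1ccc(OCc2ccccc2)c(OCc2ccccc2)c1
F4 | step 8 | O-silylated hexa-O-benzylphylloflavan, (2R,3S)-5,7-bis(benzyloxy)-2-[3,4-bis(benzyloxy)phenyl]chroman-3-yl (3S)-5-[3,4-bis(benzyloxy)phenyl]-3-[(tert-butyldimethylsilyl)oxy]pentanoate | O=C(C[C@@H](O[Si](C)(C)C(C)(C)C)CCc1ccc(OCc2ccccc2)c(OCc2ccccc2)c1)O[C@H]1Cc2c(OCc3ccccc3)cc(OCc3ccccc3)cc2O[C@@H]1c1ccc(OCc2ccccc2)c(OCc2ccccc2)c1
F5 | step 7 | 3,4-bis(benzyloxy)benzylmagnesium chloride | Cl[Mg]Cc1ccc(OCc2ccccc2)c(OCc2ccccc2)c1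
F6 | step 7 | (2S)-1-chloro-4-[3,4-bis(benzyloxy)phenyl]butan-2-ol | ClC[C@@H](O)CCc1ccc(OCc2ccccc2)c(OCc2ccccc2)c1
F0 | step 9 | none | none
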